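**Strategy.** Locants follow azulene numbering (cyclopentane C1, C2, C3, C3a, C8a; cycloheptene C3a–C8a). The cyclopentane is closed last, on a preformed cycloheptadiene, by an intramolecular nitrile oxide cycloaddition: the dipole carbon (C1), tethered through C2–C3 to the quaternary C3a, adds across C8=C8a. One operation forms C1–C8a and O–C8, i.e. the cyclopentane plus a temporary isoxazoline, and exploits the cis ring fusion (C3a/C8a) and the syn relation of the C8–O and C8a–C1 bonds. The precursor is a 1,3-cycloheptadiene with a 3-(hydroxyimino)propyl chain at C3a; its C3a/C4 centres come from an iridium-catalysed tert-(hydroxy)prenylation, and the C1/C2 cis-diol from a late dihydroxylation.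

Key step: step 9

Remarks on the chemistry:
- Assumption: the Ir-catalysed coupling of step 1 is taken to give the anti (secondary OH / CH2OH) diastereomer through an (E)-σ-allyl chair transition state; the Tol-BINAP antipode is chosen that leads to (2S,3S)-4.
- Racemic 2 suffices, because its stereocentre is lost in the π-allyl.
- Compounds 11 and 12 are carried as epimer mixtures at the carbinol carbon (future C8a), which becomes sp2 in step 7.
- TBS = tert-butyldimethylsilyl, TES = triethylsilyl.

Step 1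
Reactants: 1 3-methylbut-3-en-1-ol; 2 2-methyl-2-vinyloxirane (racemic)
Product: 4 (2S,3S)-2-ethenyl-2,5-dimethylhex-5-ene-1,3-diol, via 3-methylbut-3-enal 3 (not isolated)
Conditions: π-allyl-Ir C,O-benzoate of Tol-BINAP (one antipode) and 4-cyano-3-nitrobenzoic acid (5 mol%), K3PO4 (5 mol%), THF, 60 °C
Reagents that add atoms: none
Why: Iridium-catalysed transfer-hydrogenative carbonyl tert-(hydroxy)prenylation: the catalyst dehydrogenates 1 to aldehyde 3 and opens the vinyl epoxide to an (E)-σ-allyl species that adds through a chair transition state, so that the quaternary C3a and the C4 carbinol should form anti, with the ligand antipode fixing the absolute sense of both.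

Step 2
Reactants: 4 (2S,3S)-2-ethenyl-2,5-dimethylhex-5-ene-1,3-diol
Product: 5 bis-TBS ether of 4
Conditions: TBSOTf (2.4 equiv), 2,6-lutidine, CH2Cl2, −78 → 0 °C
Reagents that add atoms: tert-butyldimethylsilyl trifluoromethanesulfonate, CC(C)(C)[Si](C)(C)OS(=O)(=O)C(F)(F)F
Why: Silylation of both hydroxyls (the silyl triflate is needed for the neopentyl secondary one) protects O4 for the whole route and masks the primary alcohol during hydroformylation.

Step 3
Reactants: 5 bis-TBS ether of 4
Product: 7 dimethyl acetal of the chain-extended aldehyde, via linear aldehyde 6 (not isolated)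
Conditions: Rh(acac)(CO)2 (2 mol%), Xantphos (4 mol%), CO/H2 (1:1, 10 bar), HC(OMe)3, PPTS (5 mol%), toluene, 60 °C
Reagents that add atoms: carbon monoxide, [C-]#[O+]; trimethyl orthoformate, COC(OC)OC
Why: Tandem rhodium-catalysed hydroformylation–acetalisation: the vinyl group on the quaternary carbon can only give the linear aldehyde (the future C1), the 1,1-disubstituted alkene should react far more slowly, and the aldehyde is trapped in situ as its dimethyl acetal.

Step 4
Reactants: 7 dimethyl acetal
Product: 8 (2S,3S)-3-(tert-butyldimethylsilyloxy)-2-(3,3-dimethoxypropyl)-2,5-dimethylhex-5-en-1-ol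
Conditions: TBAF (1.1 equiv), THF, 0 °C
Reagents that add atoms: none
Why: Fluoride-mediated desilylation is faster at the primary than at the neopentyl secondary silyl ether, and the basic medium keeps the acetal from cyclising onto the freed hydroxyl.

Step 5
Reactants: 8 (2S,3S)-3-(tert-butyldimethylsilyloxy)-2-(3,3-dimethoxypropyl)-2,5-dimethylhex-5-en-1-ol; 9 allyl acetate
Product: 11 homoallylic alcohol (both carbinol epimers), via neopentyl aldehyde 10 (not isolated)
Conditions: [Ir(cod)Cl]2 (2.5 mol%), rac-BINAP (5 mol%), Cs2CO3 (20 mol%), 3-nitrobenzoic acid (10 mol%), THF, 100 °C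
Reagents that add atoms: none
Why: Iridium-catalysed transfer-hydrogenative carbonyl allylation from the alcohol oxidation level: the primary alcohol is dehydrogenated to the non-enolisable aldehyde 10, which is allylated in situ; the new carbinol centre is left uncontrolled on purpose, because step 7 destroys it.

Step 6
Reactants: 11 homoallylic alcohol
Product: 12 cycloheptenol (both carbinol epimers)
Conditions: Grubbs II (5 mol%), CH2Cl2 (5 mM), 40 °C
Reagents that add atoms: none
Why: Ring-closing metathesis between the monosubstituted and the 1,1-disubstituted alkene should close the seven-membered ring as the trisubstituted C6=C7 alkene, helped by the quaternary C3a.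

Step 7
Reactants: 12 cycloheptenol
Product: 13 (6S,7S)-6-(tert-butyldimethylsilyloxy)-7-(3,3-dimethoxypropyl)-4,7-dimethylcyclohepta-1,3-diene
Conditions: Martin sulfurane, CH2Cl2, 0 °C → rt
Reagents that add atoms: none
Why: Dehydration of the secondary alcohol with Martin sulfurane can only remove an allylic C8–H, because C3a is quaternary, so both epimers should give the conjugated C6=C7–C8=C8a diene.

Step 8
Reactants: 13 cycloheptadiene acetal
Product: 14 3-[(1S,7S)-7-(tert-butyldimethylsilyloxy)-1,5-dimethylcyclohepta-2,4-dien-1-yl]propanal oxime (E/Z)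
Conditions: NH2OH·HCl, THF/H2O (4:1), 40 °C; NaHCO3 work-up
Reagents that add atoms: hydroxylamine hydrochloride, NO.Cl
Why: The acidic hydroxylammonium salt hydrolyses the dimethyl acetal and condenses with the liberated aldehyde (oxime formation); the oxime geometry is irrelevant.

Step 9
Reactants: 14 aldoxime
Product: 17 tricyclic isoxazoline (3aS,4S,8S,8aS; C1=N–O–C8; 4-OTBS), via hydroximoyl chloride 15 (not isolated), via nitrile oxide 16 (not isolated)
Conditions: aq. NaOCl, CH2Cl2 (high dilution), 0 °C → rt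
Reagents that add atoms: none
Why: Hypochlorite chlorinates the aldoxime to hydroximoyl chloride 15, which loses HCl to nitrile oxide 16; this adds to the C8=C8a bond in a concerted, suprafacial Huisgen [3+2] cycloaddition, the well-known intramolecular nitrile oxide–alkene cycloaddition of a 5-hexenyl-type dipole. The cyclopentane closes through the C1–C8a bond in the exo mode of the three-atom tether (C2, C3, C3a), and the isoxazoline closes in the same event through the O–C8 bond. C8a is controlled by the quaternary C3a, because the short tether can deliver the dipole only to the alkene face that carries the C3 methylene, which enforces the cis ring fusion. C8 is controlled by the suprafacial addition, which places O8 on the same face as the new C8a–C1 bond. The step needs site selectivity (C8=C8a, not C6=C7) and regioselectivity (carbon to C8a, oxygen to C8); both follow from the tether length and agree with the usual preference of nitrile oxides to put oxygen on the internal carbon of a 1,3-diene. The C4 silyloxy group sits on the opposite ring face and should not interfere, and dilution should suppress dimerisation of the dipole.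

Step 10
Reactants: 17 tricyclic isoxazoline
Product: 19 (3aS,4S,8S,8aR)-4-(tert-butyldimethylsilyloxy)-8-hydroxy-3a,6-dimethyl-3,3a,4,5,8,8a-hexahydroazulen-1(2H)-one, via hydroxy imine 18 (not isolated)
Conditions: Mo(CO)6, MeCN/H2O (15:1), 80 °C
Reagents that add atoms: water, O
Why: Reductive N–O cleavage of the isoxazoline with Mo(CO)6 gives β-hydroxy imine 18, hydrolysed in situ to the β-hydroxy ketone under neutral conditions that should spare both alkenes and avoid β-elimination; no stereocentre is touched.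

Step 11
Reactants: 20 4-hydroxybenzoic acid
Product: 22 4-(tert-butyldimethylsilyloxy)benzoic acid, via bis-silylated benzoate 21 (not isolated)
Conditions: TBSCl (2.2 equiv), imidazole, DMF, rt; then AcOH/THF/H2O, rt
Reagents that add atoms: tert-butyldimethylsilyl chloride, CC(C)(C)[Si](C)(C)Cl
Why: Bis-silylation followed by selective hydrolysis of the labile silyl ester leaves the aryl silyl ether, a phenol protection that falls together with the C4 silyl ether in the last step.

Step 12
Reactants: 19 β-hydroxy ketone; 22 4-(tert-butyldimethylsilyloxy)benzoic acid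
Product: 23 (3aS,4S,8S,8aR)-4-(tert-butyldimethylsilyloxy)-3a,6-dimethyl-1-oxo-1,2,3,3a,4,5,8,8a-octahydroazulen-8-yl 4-(tert-butyldimethylsilyloxy)benzoate
Conditions: EDC·HCl, DMAP (cat.), CH2Cl2, 0 °C → rt
Reagents that add atoms: none
Why: Steglich esterification of the only free hydroxyl (C8–OH) under near-neutral conditions installs the aroyl group, which also deactivates the C6=C7 alkene for step 15.

Step 13
Reactants: 23 keto ester
Product: 25 C1=C2 enol triflate of 23, via potassium enolate 24 (not isolated)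
Conditions: KHMDS (1.1 equiv), THF, −78 °C; then PhNTf2, −78 → 0 °C
Reagents that add atoms: N-phenyl-bis(trifluoromethanesulfonimide), O=S(=O)(N(c1ccccc1)S(=O)(=O)C(F)(F)F)C(F)(F)F
Why: Kinetic deprotonation should take place at the unhindered C2 methylene and not at the ring-fusion C8a–H, and O-triflation of the enolate gives the C1=C2 enol triflate.

Step 14
Reactants: 25 enol triflate; 26 isopropylzinc bromide
Product: 27 (3aS,4S,8S,8aR)-4-(tert-butyldimethylsilyloxy)-3a,6-dimethyl-1-(propan-2-yl)-3,3a,4,5,8,8a-hexahydroazulen-8-yl 4-(tert-butyldimethylsilyloxy)benzoate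
Conditions: Pd(dppf)Cl2 (5 mol%), THF, rt → 40 °C
Reagents that add atoms: none
Why: Negishi cross-coupling of the alkenyl triflate with the secondary alkylzinc reagent (the dppf ligand limits β-hydride isomerisation) places the isopropyl group on C1 of the C1=C2 alkene.

Step 15
Reactants: 27 isopropyl alkene
Product: 28 (1R,2S,3aS,4S,8S,8aR)-1,2-diol of 27
Conditions: OsO4 (5 mol%), NMO, acetone/H2O, 0 °C → rt
Reagents that add atoms: N-methylmorpholine N-oxide, C[N+]1([O-])CCOCC1; water, O
Why: Upjohn syn-dihydroxylation: the cyclopentene should react in preference to the C6=C7 alkene, which is deactivated by its allylic aroyloxy group, and osmium should add to the convex face anti to the C8a–C8 and C3a–C4 bonds, which sets C1 and C2 as the cis-diol on the side of H-8a and the angular methyl.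

Step 16
Reactants: 28 diol
Product: 29 2-O-acetate of 28
Conditions: Ac2O, pyridine, DMAP (cat.), CH2Cl2, 0 °C → rt
Reagents that add atoms: acetic anhydride, CC(=O)OC(C)=O
Why: Acetylation should take place at the secondary C2–OH only, because the tertiary C1–OH is unreactive under these conditions.

Step 17
Reactants: 29 acetate
Product: 30 (1R,2S,3aS,4S,8S,8aR)-2-acetoxy-1,4-dihydroxy-3a,6-dimethyl-1-(propan-2-yl)-1,2,3,3a,4,5,8,8a-octahydroazulen-8-yl 4-hydroxybenzoate (target)
Conditions: HF·pyridine, pyridine, THF, 0 °C → rt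
Reagents that add atoms: none
Why: Fluoride-mediated cleavage of the alkyl and the aryl silyl ether should free C4–OH and the phenol without touching the acetate, the benzoate or the tertiary alcohol.

**Compound list**

1 | 3-methylbut-3-en-1-ol | CC(=C)CCO | starting material
2 | 2-methyl-2-vinyloxirane (racemic) | CC1(C=C)CO1 | starting material
3 | 3-methylbut-3-enal | CC(=C)CC=O | intermediate (not isolated)
4 | (2S,3S)-2-ethenyl-2,5-dimethylhex-5-ene-1,3-diol | C=C[C@](CO)(C)[C@@H](O)CC(C)=C | intermediate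
5 | (2S,3S)-1,3-bis(tert-butyldimethylsilyloxy)-2-ethenyl-2,5-dimethylhex-5-ene | C=C[C@](CO[Si](C)(C)C(C)(C)C)(C)[C@@H](O[Si](C)(C)C(C)(C)C)CC(C)=C | intermediate
6 | (4S,5S)-5-(tert-butyldimethylsilyloxy)-4-[(tert-butyldimethylsilyloxy)methyl]-4,7-dimethyloct-7-enal | O=CCC[C@](CO[Si](C)(C)C(C)(C)C)(C)[C@@H](O[Si](C)(C)C(C)(C)C)CC(C)=C | intermediate (not isolated)
7 | dimethyl acetal of 6 | COC(OC)CC[C@](CO[Si](C)(C)C(C)(C)C)(C)[C@@H](O[Si](C)(C)C(C)(C)C)CC(C)=C | intermediate
8 | (2S,3S)-3-(tert-butyldimethylsilyloxy)-2-(3,3-dimethoxypropyl)-2,5-dimethylhex-5-en-1-ol | COC(OC)CC[C@](CO)(C)[C@@H](O[Si](C)(C)C(C)(C)C)CC(C)=C | intermediate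
9 | allyl acetate | CC(=O)OCC=C | starting material
10 | (2R,3S)-3-(tert-butyldimethylsilyloxy)-2-(3,3-dimethoxypropyl)-2,5-dimethylhex-5-enal | COC(OC)CC[C@](C=O)(C)[C@@H](O[Si](C)(C)C(C)(C)C)CC(C)=C | intermediate (not isolated)
11 | (5S,6S)-6-(tert-butyldimethylsilyloxy)-5-(3,3-dimethoxypropyl)-5,8-dimethylnona-1,8-dien-4-ol (both C4 epimers) | COC(OC)CC[C@](C(O)CC=C)(C)[C@@H](O[Si](C)(C)C(C)(C)C)CC(C)=C | intermediate
12 | (6S,7S)-6-(tert-butyldimethylsilyloxy)-7-(3,3-dimethoxypropyl)-4,7-dimethylcyclohept-3-en-1-ol (both C1 epimers) | COC(OC)CC[C@]1(C)[C@@H](O[Si](C)(C)C(C)(C)C)CC(C)=CCC1O | intermediate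
13 | (6S,7S)-6-(tert-butyldimethylsilyloxy)-7-(3,3-dimethoxypropyl)-4,7-dimethylcyclohepta-1,3-diene | COC(OC)CC[C@]1(C)[C@@H](O[Si](C)(C)C(C)(C)C)CC(C)=CC=C1 | intermediate
14 | 3-[(1S,7S)-7-(tert-butyldimethylsilyloxy)-1,5-dimethylcyclohepta-2,4-dien-1-yl]propanal oxime (E/Z) | ON=CCC[C@]1(C)[C@@H](O[Si](C)(C)C(C)(C)C)CC(C)=CC=C1 | intermediate
15 | N-hydroxy-3-[(1S,7S)-7-(tert-butyldimethylsilyloxy)-1,5-dimethylcyclohepta-2,4-dien-1-yl]propanimidoyl chloride | ON=C(Cl)CC[C@]1(C)[C@@H](O[Si](C)(C)C(C)(C)C)CC(C)=CC=C1 | intermediate (not isolated)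
16 | 3-[(1S,7S)-7-(tert-butyldimethylsilyloxy)-1,5-dimethylcyclohepta-2,4-dien-1-yl]propanenitrile oxide | [O-][N+]#CCC[C@]1(C)[C@@H](O[Si](C)(C)C(C)(C)C)CC(C)=CC=C1 | intermediate (not isolated)
17 | tricyclic isoxazoline: (3aS,4S,8S,8aS)-hydroazulene with C1=N–O–C8 bridge, 4-OTBS, 3a,6-dimethyl, C6=C7 | C1C[C@]2(C)[C@@H](O[Si](C)(C)C(C)(C)C)CC(C)=C[C@@H]3ON=C1[C@@H]32 | intermediate
18 | β-hydroxy imine (1-imino analogue of 19) | C1C[C@]2(C)[C@@H](O[Si](C)(C)C(C)(C)C)CC(C)=C[C@H](O)[C@@H]2C1=N | intermediate (not isolated)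
19 | (3aS,4S,8S,8aR)-4-(tert-butyldimethylsilyloxy)-8-hydroxy-3a,6-dimethyl-3,3a,4,5,8,8a-hexahydroazulen-1(2H)-one | C1C[C@]2(C)[C@@H](O[Si](C)(C)C(C)(C)C)CC(C)=C[C@H](O)[C@@H]2C1=O | intermediate
20 | 4-hydroxybenzoic acid | OC(=O)c1ccc(O)cc1 | starting material
21 | tert-butyldimethylsilyl 4-(tert-butyldimethylsilyloxy)benzoate | CC(C)(C)[Si](C)(C)OC(=O)c1ccc(O[Si](C)(C)C(C)(C)C)cc1 | intermediate (not isolated)
22 | 4-(tert-butyldimethylsilyloxy)benzoic acid | OC(=O)c1ccc(O[Si](C)(C)C(C)(C)C)cc1 | intermediate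
23 | (3aS,4S,8S,8aR)-4-(tert-butyldimethylsilyloxy)-3a,6-dimethyl-1-oxo-1,2,3,3a,4,5,8,8a-octahydroazulen-8-yl 4-(tert-butyldimethylsilyloxy)benzoate | C1C[C@]2(C)[C@@H](O[Si](C)(C)C(C)(C)C)CC(C)=C[C@H](OC(=O)c3ccc(O[Si](C)(C)C(C)(C)C)cc3)[C@@H]2C1=O | intermediate
24 | potassium enolate of 23 (C1–O−, C1=C2) | [K+].[O-]C1=CC[C@]2(C)[C@@H](O[Si](C)(C)C(C)(C)C)CC(C)=C[C@H](OC(=O)c3ccc(O[Si](C)(C)C(C)(C)C)cc3)[C@@H]21 | intermediate (not isolated)
25 | (3aS,4S,8S,8aR)-4-(tert-butyldimethylsilyloxy)-3a,6-dimethyl-1-(trifluoromethylsulfonyloxy)-3,3a,4,5,8,8a-hexahydroazulen-8-yl 4-(tert-butyldimethylsilyloxy)benzoate | FC(F)(F)S(=O)(=O)OC1=CC[C@]2(C)[C@@H](O[Si](C)(C)C(C)(C)C)CC(C)=C[C@H](OC(=O)c3ccc(O[Si](C)(C)C(C)(C)C)cc3)[C@@H]21 | intermediate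
26 | isopropylzinc bromide | CC(C)[Zn]Br | starting material
27 | (3aS,4S,8S,8aR)-4-(tert-butyldimethylsilyloxy)-3a,6-dimethyl-1-(propan-2-yl)-3,3a,4,5,8,8a-hexahydroazulen-8-yl 4-(tert-butyldimethylsilyloxy)benzoate | CC(C)C1=CC[C@]2(C)[C@@H](O[Si](C)(C)C(C)(C)C)CC(C)=C[C@H](OC(=O)c3ccc(O[Si](C)(C)C(C)(C)C)cc3)[C@@H]21 | intermediate
28 | (1R,2S,3aS,4S,8S,8aR)-4-(tert-butyldimethylsilyloxy)-1,2-dihydroxy-3a,6-dimethyl-1-(propan-2-yl)-1,2,3,3a,4,5,8,8a-octahydroazulen-8-yl 4-(tert-butyldimethylsilyloxy)benzoate | O[C@H]1C[C@]2(C)[C@@H](O[Si](C)(C)C(C)(C)C)CC(C)=C[C@H](OC(=O)c3ccc(O[Si](C)(C)C(C)(C)C)cc3)[C@@H]2[C@]1(O)C(C)C | intermediate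
29 | 2-O-acetate of 28 | CC(=O)O[C@H]1C[C@]2(C)[C@@H](O[Si](C)(C)C(C)(C)C)CC(C)=C[C@H](OC(=O)c3ccc(O[Si](C)(C)C(C)(C)C)cc3)[C@@H]2[C@]1(O)C(C)C | intermediate
30 | (1R,2S,3aS,4S,8S,8aR)-2-acetoxy-1,4-dihydroxy-3a,6-dimethyl-1-(propan-2-yl)-1,2,3,3a,4,5,8,8a-octahydroazulen-8-yl 4-hydroxybenzoate | CC(=O)O[C@H]1C[C@]2(C)[C@@H](O)CC(C)=C[C@H](OC(=O)c3ccc(O)cc3)[C@@H]2[C@]1(O)C(C)C | target

**Step count and risks**

Total step count: 17. Longest linear sequence: 16 steps (steps 1–10 and 12–17; step 11 is a one-step side branch).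

Steps most likely to fail:

1. Step 13. The danger is deprotonation at the ring-fusion C8a–H followed by E1cB loss of the C8 carboxylate; the same allylic ester could also be ionised by Pd(0) in step 14. The fallback sets out from 19 and returns at 27, carrying O8 as a silyl ether, which is no leaving group. Silylation (TESOTf, 2,6-lutidine) should give the 8-O-triethylsilyl ketone F6. Enolisation and triflation (KHMDS, PhNTf2) should give the enol triflate F7, and Negishi coupling with 26 the isopropyl alkene F8. Mild acid (PPTS, MeOH, 0 °C) should cleave the triethylsilyl ether selectively to the allylic alcohol F9, which is esterified with 22 (EDC, DMAP) to rejoin the route at 27.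

2. Step 1. The danger is migration of the 1,1-disubstituted alkene into conjugation in the transient β,γ-unsaturated aldehyde before C–C coupling, and erosion of the anti selectivity. The fallback sets out from 2 and returns at 5, with the alkene masked as a ketone ketal. Commercial 2-(2-methyl-1,3-dioxolan-2-yl)ethanol is coupled with 2 under the same iridium conditions to give the ketal diol F1. Silylation (TBSOTf) should give the bis-silyl ether F2, deketalisation (cat. I2, acetone) the methyl ketone F3, and Wittig methylenation (Ph3P=CH2) compound 5.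

3. Step 3. The danger is sluggish hydroformylation of the hindered vinyl group with competing reaction at the 1,1-disubstituted alkene, or loss of the primary silyl ether during the in-situ acetalisation. The fallback sets out from 5 and returns at 7. Aldehyde-selective (nitrite-modified) Wacker oxidation of the vinyl group should give the two-carbon aldehyde F4. Wittig reaction with methoxymethylenetriphenylphosphorane should give the methyl enol ether F5, and acid-catalysed addition of methanol (PPTS, MeOH, 0 °C) the dimethyl acetal 7.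

**Further compounds**

F1 | step 1 | (2S,3S)-2-ethenyl-2-methyl-4-(2-methyl-1,3-dioxolan-2-yl)butane-1,3-diol | C=C[C@](CO)(C)[C@@H](O)CC1(C)OCCO1
F2 | step 1 | bis-TBS ether of F1 | C=C[C@](CO[Si](C)(C)C(C)(C)C)(C)[C@@H](O[Si](C)(C)C(C)(C)C)CC1(C)OCCO1
F3 | step 1 | (4S,5S)-4-(tert-butyldimethylsilyloxy)-5-[(tert-butyldimethylsilyloxy)methyl]-5-methylhept-6-en-2-one | C=C[C@](CO[Si](C)(C)C(C)(C)C)(C)[C@@H](O[Si](C)(C)C(C)(C)C)CC(C)=O
F4 | step 3 | (3S,4S)-4-(tert-butyldimethylsilyloxy)-3-[(tert-butyldimethylsilyloxy)methyl]-3,6-dimethylhept-6-enal | O=CC[C@](CO[Si](C)(C)C(C)(C)C)(C)[C@@H](O[Si](C)(C)C(C)(C)C)CC(C)=C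
F5 | step 3 | methyl enol ether of the homologated aldehyde (E/Z) | COC=CC[C@](CO[Si](C)(C)C(C)(C)C)(C)[C@@H](O[Si](C)(C)C(C)(C)C)CC(C)=C
F6 | step 13 | 8-O-triethylsilyl ether of 19 | C1C[C@]2(C)[C@@H](O[Si](C)(C)C(C)(C)C)CC(C)=C[C@H](O[Si](CC)(CC)CC)[C@@H]2C1=O
F7 | step 13 | C1=C2 enol triflate of F6 | FC(F)(F)S(=O)(=O)OC1=CC[C@]2(C)[C@@H](O[Si](C)(C)C(C)(C)C)CC(C)=C[C@H](O[Si](CC)(CC)CC)[C@@H]21
F8 | step 13 | 1-isopropyl alkene with 8-O-triethylsilyl ether | CC(C)C1=CC[C@]2(C)[C@@H](O[Si](C)(C)C(C)(C)C)CC(C)=C[C@H](O[Si](CC)(CC)CC)[C@@H]21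
F9 | step 13 | (3aS,4S,8S,8aR)-4-(tert-butyldimethylsilyloxy)-3a,6-dimethyl-1-(propan-2-yl)-3,3a,4,5,8,8a-hexahydroazulen-8-ol | CC(C)C1=CC[C@]2(C)[C@@H](O[Si](C)(C)C(C)(C)C)CC(C)=C[C@H](O)[C@@H]21
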